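Germacrane numbering is used for every ring compound: C1 ketone, C10 its methyl- and oxygen-bearing neighbour, C4=C5 the ring alkene, C6 the lactone carbinol, C7=C11 the butenolide alkene, C8 the ester carbinol, C12 the lactone carbonyl, C13 the acetoxymethyl carbon.

## Structural features

The target is a germacranolide: a ten-membered carbocycle (C1–C10) fused through C6 and C7 to a butenolide (O6–C12(=O)–C11=C7) whose tetrasubstituted C7=C11 bond carries C13 as an acetoxymethyl group. The carbocycle holds the C1 ketone next to the quaternary C10 (methyl, acetoxy; S), a ring-cis (Z) trisubstituted C4=C5 alkene, the bis-allylic lactone carbinol C6 (R) and the allylic methacrylate carbinol C8 (S). C6 and C8 flank C7, and C10 stands 1,3 to C8 across C9. The fragile groups are the methacrylate (Michael acceptor, polymerisable), the primary allylic acetate, the tertiary α-acetoxy ketone and the doubly allylic C6–H γ to the lactone carbonyl; a free C8 hydroxyl under base can also pull the lactone from O6 to O8. The real difficulty is threefold: a Z-configured ten-membered ring, a quaternary C10 with no neighbouring stereocentre to steer it, and two one-carbon arms on C11 that differ only in oxidation level. The key step exploits the masked 1,5-diene C10=C1–C2–C3–C4=C5 (the C1/C10 ketol as an enol ether, C4=C5 as an enone with C6). This is the retron of a bicyclo[2.2.0]hexane cycloreversion, so the ten-membered ring can be grown out of a fused four- and six-membered ring pair. The ring-trans C1=C10 enol ether that results is a planar-chiral unit, and its sense, fixed by the tricyclic precursor, is what later decides C10.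

## Logic of the disconnections

28 ⇒ 27. The C8–O acyl bond is cut first, so that the polymerisable, conjugate-acceptor ester is carried through no other step. The forward acylation must be fast and only weakly basic so that the lactone does not shift to O8.

27 ⇒ 26. The O8–Si bond is cut next. One silyl group survives the whole route and leaves under acidic fluoride, which two acetates, a lactone and a ketone tolerate.

26 ⇒ 24. Both acetyl C–O bonds (O10 and O13) are cut together. One operation serves a primary and a tertiary hydroxyl; the demand is a catalyst strong enough for the tertiary α-ketol.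

24 ⇒ 25 ⇒ 22. The lactone C12–O6 bond and the C12 carbonyl level are traced back to the symmetric 2-alkylidene-1,3-diol of 22. No oxidant can tell the two arms of 22 apart, and only the arm cis to O6 can lactonise. The plan therefore oxidises both arms (25) and then returns the one remaining aldehyde to the alcohol (24). The gain is a geometry-free, symmetric C11 unit; the demand is a chemoselective aldehyde reduction beside a hindered ketone.

22 ⇒ 19. The C10–O bond and the C1 carbonyl are traced to the C1=C10 silyl enol ether; the acetonide and the triethylsilyl group come off in the same operation. The enol ether silicon (triethylsilyl) is deliberately different from the C8 silicon (tert-butyldimethylsilyl), so that O10 can be freed alone. The forward oxidation must hit only the enol ether, and only from the face that gives (10S).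

19 ⇒ 18. The C6–H bond is cut. While C1 is still masked as the enol ether, C6 is the only carbonyl, which removes any ketone-versus-ketone question. The demand is catalyst control between two alkenyl flanks.

18 ⇒ 17. The key reconnection joins C1 to C4 and C5 to C10, folding the ten-membered ring into a cis-anti-cis tricyclo[4.4.0.0(2,5)]decanone. A medium-ring closure is exchanged for a ring opening driven by strain; the demand is that the diyl cleaves C5–C10, not C2–C3, and gives ring-cis C4=C5.

17 ⇒ 13 + 14. The C7=C11 bond is cut to the C7 methylene ketone and a symmetric three-carbon ketone. Symmetry removes any E/Z problem; the demand is regioselective enolisation at C7 and dehydration without loss of the C8 silyloxy group.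

13 ⇒ 7 + 12. The C1–C10 and C4–C5 bonds are cut to a six-membered enone and a four-membered enol ether. The forward cycloaddition must be head-to-tail, cis-anti-cis and anti to the C8 silyloxy group. A tricycle drawn with the cyclobutane syn to O8 is the wrong diastereomer: it is not what the cycloaddition should deliver, and peripheral oxidation of its ring-opened enol ether would end at the C10 epimer. 13 and 17 therefore carry the cyclobutane anti to O8.

7 ⇒ 5 (through 6). The C10–methyl bond is cut and the carbonyl transposed from C6 back to C10. A known enantiopure enone becomes the carrier of C8; the demand is clean 1,2-addition and an oxidative 1,3-shift.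

5 ⇒ 1 (through 3 and 2). The C5=C6 alkene and C10 carbonyl are traced to an all-cis triol that is desymmetrised by an enzyme. C8 thus comes from a meso compound with no loss of half the material; the demand is an enzyme of the right sense.

12 ⇒ 8 (through 11 and 9). The O–Si bond and the C4–methyl bond are cut back to the parent four-membered ketone. The demand is monoalkylation without self-condensation and silylation toward the more substituted enol ether.

## Other disconnections considered

Alternative 1: The cut removes C6–C7, C11–C12 and C12–O at once. It leads from the ketal-protected core A2 back to the open-chain (Z)-enal A1, in which C6 is the aldehyde carbon and C7≡C11 an alkyne that already carries C13 as a propargylic acetate. Forward, a carbonylative hetero-Pauson–Khand reaction on Ru3(CO)12 or Mo(CO)6 would stitch aldehyde, alkyne and CO into the butenolide while the ten-membered ring closes.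
- In its favour: one step makes both rings and delivers the lactone at its final oxidation level. C12 (from CO) and C13 are different from the start, which is better than the chosen plan, where the two arms of a symmetric diol are sorted out late. Only ketal removal, desilylation and acylation would remain afterwards, against seven steps here; this too is better.
- Against it: the reaction type is established for tethers that close five- or six-membered carbocycles. Here the metallacycle must form across a seven-atom tether, so entropy, transannular strain and intermolecular coupling all oppose it. Only the remote C8 centre biases the aldehyde face, so C6 has no dependable control element. The Z enal may isomerise and the propargylic acetate may ionise on a low-valent metal carbonyl at the temperatures needed.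
- Comparison: on step economy the alternative is shorter after the key step and about equal before it. On structure it avoids the photochemical step and the planar-chirality relay. On mechanism it is the weaker plan, because the chosen route opens strained small rings instead of closing a medium ring against entropy.

Alternative 2: The cut is the C1–C6 bond. The dione A4 goes back to the cis-fused decalin-1,6-diol A3, whose cyclohexene ring (C4=C5) would come from ring-closing metathesis. Forward, Pb(OAc)4 cleaves the ditertiary glycol through a cyclic plumbate, both carbinol carbons become ketones and the two six-membered rings merge.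
- In its favour: only six-membered rings are ever closed and the Z alkene is guaranteed by the cyclohexene. Glycol cleavage near room temperature is mechanistically at least as safe as a cycloreversion at 185 °C (the equal or the better on this point). C10, C8 and C7 are set on a rigid bicycle, which is better than relaying C10 through a planar-chiral enol ether.
- Against it: A4 emerges with two free ketones that must be told apart when C6 is reduced, the very problem the chosen plan avoids by keeping C1 masked. A4 has no C11, so the whole butenolide must still be built on the ten-membered ring from the C7 ether (deprotection, oxidation to a 6,7-dione, olefination of a hindered ketone, reduction, lactonisation). A3 carries five stereocentres, two of them tertiary carbinols.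
- Comparison: better stereocontrol at C10 and a safer mechanism, but clearly worse step economy before and after the key step. The chosen plan attaches the C11 unit before the ring is opened.

Alternative 3: The cut is C2–C3 through a Claisen retron. The furan-fused cyclodecenone A6 goes back to the eight-membered cyclic enol ether A5, with an isopropenyl group on C5. Forward, heating shifts the C2=C1–O–C5–C4=C3 array: O–C5 breaks, C2–C3 forms, C1 becomes the ketone and the ring grows from eight to ten atoms.
- In its favour: the reaction is concerted and needs no light. The C1 ketone and the C10 oxygen (set earlier on an ordinary lactone precursor) appear without any enol ether oxidation, which is better than the chosen plan for C10. The furan tells C12 (ring CH) from C13 (silyloxymethyl) from the start, also better than the symmetric diol.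
- Against it: the eight-membered lactone behind A5 (methylenated with Cp2TiMe2) is itself a medium ring that must be closed, so the entropic problem is moved, not removed. C5 is both allylic and furfuryl, so ionisation or a 1,3-shift may compete at Claisen temperatures. Whether the ring-expanding transition state gives the Z or the E trisubstituted alkene rests on ring-strain arguments only. Afterwards the furan must be oxidised regioselectively and C6 created by a reduction with no catalyst handle.
- Comparison: on structure the alternative is the equal or the better at C10 and at C12/C13. On mechanism both are thermal processes above 150 °C, but the chosen one has direct precedent for ten-membered rings from bicyclo[2.2.0]hexanes. On step economy it is similar before the key step and longer after it.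

Key step: step 11

Assumption: the lipase is taken to acetylate the enantiotopic hydroxyl of 2 that leads to 3; enzymes of either preference exist for this class of meso diols.

## Route

Step 1
Reactants: 1 cis,cis-cyclohexane-1,3,5-triol
Product: 2 meso cis,cis-5-(tert-butyldimethylsilyloxy)cyclohexane-1,3-diol
Conditions: TBSCl (0.9 equiv), imidazole, DMF, 0 °C → rt
Reagents that add atoms: tert-butyldimethylsilyl chloride, CC(C)(C)[Si](C)(C)Cl
Why: Monosilylation of a triol whose three hydroxyls are equivalent, so the first silylation is unambiguous; bis-silylated material is separable, unreacted 1 is recovered, and the product is meso, so no stereochemical decision is taken here.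

Step 2
Reactants: 2 meso cis,cis-5-(tert-butyldimethylsilyloxy)cyclohexane-1,3-diol
Product: 3 (1R,3S,5S)-3-(tert-butyldimethylsilyloxy)-5-hydroxycyclohexyl acetate (all-cis)
Conditions: Candida antarctica lipase B (immobilised), vinyl acetate, t-BuOMe, 30 °C
Reagents that add atoms: vinyl acetate, CC(=O)OC=C
Why: Enzymatic desymmetrisation of a meso cis-1,3-diol by irreversible transesterification; the enzyme should acylate one enantiotopic hydroxyl much faster than the other, which fixes the absolute configuration of the future C8 without discarding half of the material.

Step 3
Reactants: 3 (1R,3S,5S)-3-(tert-butyldimethylsilyloxy)-5-hydroxycyclohexyl acetate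
Product: 5 (R)-5-(tert-butyldimethylsilyloxy)cyclohex-2-en-1-one, via acetoxy ketone 4 (not isolated)
Conditions: (n-Pr)4N[RuO4] (5 mol %), N-methylmorpholine N-oxide, 4 Å MS, CH2Cl2, rt; then Et3N, rt
Reagents that add atoms: none
Why: Ley–Griffith oxidation of the free carbinol followed by E1cB elimination; acetate is a far better leaving group than the silyloxide on the other β-carbon, so the alkene should form only toward the acetoxy carbon and the silyloxy stereocentre is untouched.

Step 4
Reactants: 5 (R)-5-(tert-butyldimethylsilyloxy)cyclohex-2-en-1-one
Product: 6 (5R)-5-(tert-butyldimethylsilyloxy)-1-methylcyclohex-2-en-1-ol (both C1 epimers)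
Conditions: MeLi, Et2O, −78 °C
Reagents that add atoms: methyllithium, [Li]C
Why: 1,2-Addition of a hard organolithium to the enone carbonyl at low temperature, which should outrun enolisation and loss of the β-silyloxy group; the new carbinol centre is destroyed in step 5, so its configuration does not matter.

Step 5
Reactants: 6 (5R)-5-(tert-butyldimethylsilyloxy)-1-methylcyclohex-2-en-1-ol
Product: 7 (S)-5-(tert-butyldimethylsilyloxy)-3-methylcyclohex-2-en-1-one
Conditions: IBX, DMSO, 55 °C
Reagents that add atoms: none
Why: Babler–Dauben-type oxidative 1,3-transposition of a tertiary allylic alcohol, here under neutral conditions with IBX: allylic shift of the oxygen and oxidation give the β-methyl enone; the silyloxy centre is not involved (its descriptor changes from R to S only through the priority rules).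

Step 6
Reactants: 8 cyclobutanone
Product: 9 cyclobutanone N,N-dimethylhydrazone
Conditions: Me2NNH2, MgSO4, Et2O, rt
Reagents that add atoms: 1,1-dimethylhydrazine, CN(C)N
Why: Hydrazone condensation; the hydrazone gives a non-electrophilic aza-enolate in step 7, which avoids the self-aldol and polyalkylation that beset direct alkylation of cyclobutanone.

Step 7
Reactants: 9 cyclobutanone N,N-dimethylhydrazone
Product: 11 2-methylcyclobutanone (racemic), via methylated hydrazone 10 (not isolated)
Conditions: LiN(i-Pr)2, THF, 0 °C; MeI, −78 °C → rt; then oxalic acid (aq.), Et2O, rt
Reagents that add atoms: iodomethane, CI; water, O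
Why: Aza-enolate alkylation of a metalated hydrazone followed by mild two-phase hydrolysis; monoalkylation is expected because the product hydrazone is less acidic, and the stereocentre of 11 is erased on enolisation in step 8.

Step 8
Reactants: 11 2-methylcyclobutanone (racemic)
Product: 12 1-(triethylsilyloxy)-2-methylcyclobut-1-ene
Conditions: Et3SiOTf, Et3N, CH2Cl2, 0 °C → rt
Reagents that add atoms: triethylsilyl trifluoromethanesulfonate, CC[Si](CC)(CC)OS(=O)(=O)C(F)(F)F
Why: Soft enolisation with a silyl triflate and an amine, conditions that favour the more substituted (tetrasubstituted) silyl enol ether; any less substituted regioisomer should be removable by fractional distillation.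

Step 9
Reactants: 7 (S)-5-(tert-butyldimethylsilyloxy)-3-methylcyclohex-2-en-1-one; 12 1-(triethylsilyloxy)-2-methylcyclobut-1-ene
Product: 13 cis-anti-cis tricyclo[4.4.0.0(2,5)]decanone photoadduct (C6 ketone; C1 triethylsilyloxy; C4 and C10 methyl; (8S) tert-butyldimethylsilyloxy; cyclobutane anti to O8)
Conditions: hν (366 nm, Pyrex), 12 (4 equiv), CH2Cl2 (degassed), −40 °C; then filtration through neutral Al2O3
Reagents that add atoms: none
Why: Enone–alkene [2+2] photocycloaddition through the triplet enone and a 1,4-diradical; the electron-rich enol ether should add head-to-tail, so the silyloxy-bearing C1 bonds to the β-carbon C10 and the methyl-bearing C4 to C5; the CH2CH2 bridge of the cyclobutene turns away from the six-membered ring (cis-anti-cis) and, as in conjugate additions to 5-silyloxycyclohexenones, the C10–C1 bond should form anti to the C8 silyloxy group, which sets C1, C4, C5 and C10; the alumina pass secures the cis fusion at the only epimerisable centre C5 and the syn diastereomer is removed by chromatography.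

Step 10
Reactants: 13 cis-anti-cis tricyclo[4.4.0.0(2,5)]decanone photoadduct; 14 2,2-dimethyl-1,3-dioxan-5-one
Product: 17 key-step precursor (13 with a 2,2-dimethyl-1,3-dioxan-5-ylidene group at C7), via lithium aldolate 15 (not isolated), via aldol trifluoroacetate 16 (not isolated)
Conditions: LiN(i-Pr)2, THF, −78 °C; 14, −78 °C; (CF3CO)2O, −78 °C; DBU, −78 → 0 °C
Reagents that add atoms: none
Why: Directed aldol condensation: the amide base should remove a C7 methylene proton in preference to the hindered ring-fusion C5 methine, the enolate adds to the α,α'-dioxygenated and therefore activated ketone 14, and the tertiary aldolate is trapped as its trifluoroacetate before it can revert; DBU then removes the acidic C7 proton and trifluoroacetate leaves far more readily than the C8 silyloxide (E1cB); the symmetric three-carbon unit raises no E/Z question and the C7 stereocentre of 15 and 16 disappears.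

Step 11
Reactants: 17 key-step precursor
Product: 18 (8S)-8-(tert-butyldimethylsilyloxy)-7-(2,2-dimethyl-1,3-dioxan-5-ylidene)-4,10-dimethyl-1-(triethylsilyloxy)cyclodeca-1(10),4-dien-6-one (C1=C10 ring-trans; C4=C5 ring-cis)
Conditions: PhMe (0.01 M, degassed), 2,6-di-tert-butyl-4-methylphenol (cat.), sealed base-washed glass, 185 °C
Reagents that add atoms: none
Why: Thermal cycloreversion of a bicyclo[2.2.0]hexane: the strained central C1–C4 σ bond, flanked by the silyloxy group on C1 and the fully substituted C4, should homolyse to a cyclohexane-1,4-diyl (C1, C2, C3, C4, C5, C10) that relaxes from boat to chair and then undergoes β-scission of C5–C10. The closest known reaction type is the thermolysis of cis-anti-cis enone–cyclobutene photoadducts to cis,trans-cyclodeca-1,5-dienes. The ten-membered ring is not closed by bond formation: it appears by fragmentation of the two bonds that the central cyclobutane shares with the four- and six-membered rings, so no exo or endo cyclisation mode and no entropic penalty is involved. No stereocentre is created; the alkene geometries follow from the chair diyl, in which C6 sits axial on C5 to escape A(1,2) strain with the C4 methyl and so ends cis to C3 (Z C4=C5), while C9 sits equatorial on C10 and ends trans to C2 (ring-trans C1=C10, formally Z by the priority rules because of the silyloxy group). The step needs C5–C10 scission to win over C2–C3 scission, and this is secured by the products of the former, a conjugated C4=C5–C6 enone and a tetrasubstituted enol ether, against two less substituted, unconjugated vinyl groups for the latter. The same conjugation makes a later Cope shift to a divinylcyclohexane unfavourable. The faces of C1=C10 that were bonded to C4 and C5 end up inside the ring, and because neither a methyl nor a silyloxy group can swing through a ten-membered ring this planar sense should persist and later decide C10. Dilute, degassed, acid-free conditions protect the enol ether and suppress bimolecular pathways.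

Step 12
Reactants: 18 cyclodecadienone
Product: 19 (6R,8S)-6-hydroxy analogue of 18 (bis-allylic alcohol)
Conditions: (S)-2-methyl-CBS-oxazaborolidine (0.3 equiv), catecholborane, PhMe, −78 °C
Reagents that add atoms: none
Why: Corey–Bakshi–Shibata reduction of the only carbonyl present (C1 is still an enol ether); the fully substituted alkenyl carbon C7 should act as the large group and the C5 methine as the small one, so the (S)-catalyst is expected to deliver hydride to the face that gives (6R); catecholborane at −78 °C should leave the enol ether and the alkenes alone.

Step 13
Reactants: 19 (6R,8S)-bis-allylic alcohol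
Product: 22 (6R,8S,10S)-8-(tert-butyldimethylsilyloxy)-6,10-dihydroxy-7-[1,3-dihydroxypropan-2-ylidene]-4,10-dimethylcyclodec-4-en-1-one, via silyloxy epoxide 20 (not isolated), via silyloxy ketone 21 (not isolated)
Conditions: dimethyldioxirane, acetone/CH2Cl2, −78 → −40 °C; then AcOH/THF/H2O (3:1:1), rt
Reagents that add atoms: dimethyldioxirane, CC1(C)OO1
Why: Rubottom oxidation: the tetrasubstituted silyl enol ether is by far the most electron-rich alkene (C7=C11 carries four allylic C–O bonds) and, being ring-trans, can be reached only from its outer face, so the new C10–O bond forms anti to the former C10–C5 bond and gives (10S); the silyloxy epoxide opens with 1,4-silyl shift to the α-silyloxy ketone, and aqueous acetic acid then removes the tertiary triethylsilyl group and the acetonide while the secondary tert-butyldimethylsilyl ether should stay.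

Step 14
Reactants: 22 (6R,8S,10S)-tetrol ketone
Product: 25 (6R,8S,10S)-8-(tert-butyldimethylsilyloxy)-10-hydroxy-1,13-dioxogermacra-4Z,7(11)-dien-12,6-olide (formyl butenolide), via lactol 23 (not isolated), via hydroxy lactone 24 (not isolated)
Conditions: TEMPO (0.2 equiv), PhI(OAc)2 (3.5 equiv), CH2Cl2/pH 7 buffer, rt
Reagents that add atoms: none
Why: Oxoammonium (TEMPO) oxidation of primary alcohols: the C12 aldehyde is trapped by the cis C6 hydroxyl as a lactol and oxidised on to the lactone; because the oxidant cannot tell the two CH2OH arms apart, the oxidation is run to completion so that every molecule converges on 25 whichever arm reacts first, while the secondary and tertiary hydroxyls react much more slowly.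

Step 15
Reactants: 25 formyl butenolide
Product: 24 (6R,8S,10S)-8-(tert-butyldimethylsilyloxy)-10,13-dihydroxy-1-oxogermacra-4Z,7(11)-dien-12,6-olide
Conditions: NaBH4 (0.5 equiv), CeCl3·7H2O, MeOH/CH2Cl2, −78 °C
Reagents that add atoms: none
Why: Luche reduction: 1,2-reduction of the conjugated aldehyde at −78 °C should be much faster than attack on the hindered saturated C1 ketone (quaternary C10 next door) or on the lactone, and the fully substituted C7 disfavours conjugate addition.

Step 16
Reactants: 24 dihydroxy lactone
Product: 26 (6R,8S,10S)-10,13-diacetoxy-8-(tert-butyldimethylsilyloxy)-1-oxogermacra-4Z,7(11)-dien-12,6-olide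
Conditions: Ac2O, Et3N, DMAP, CH2Cl2, rt → 35 °C
Reagents that add atoms: acetic anhydride, CC(=O)OC(C)=O
Why: DMAP-catalysed acylation; the primary allylic C13 hydroxyl reacts at once and the tertiary C10 α-ketol needs the nucleophilic catalyst and longer time; no stereocentre is touched, and the mild amine base should not epimerise C6.

Step 17
Reactants: 26 diacetate silyl ether
Product: 27 (6R,8S,10S)-10,13-diacetoxy-8-hydroxy-1-oxogermacra-4Z,7(11)-dien-12,6-olide
Conditions: HF·pyridine, pyridine, THF, 0 °C → rt
Reagents that add atoms: none
Why: Fluoride-mediated cleavage of the secondary allylic silyl ether; the acidic medium avoids acetate migration and the base-promoted shift of the lactone from O6 to O8, and acetates, lactone and ketone are stable to it.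

Step 18
Reactants: 27 C8 alcohol
Product: 28 CNP0115165.3, (6R,8S,10S)-10,13-diacetoxy-8-(methacryloyloxy)-1-oxogermacra-4Z,7(11)-dien-12,6-olide
Conditions: methacrylic anhydride, Et3N, DMAP (cat.), CH2Cl2, 0 °C
Reagents that add atoms: methacrylic anhydride, CC(=C)C(=O)OC(=O)C(C)=C
Why: DMAP-catalysed acylation of the secondary allylic alcohol with retention at C8; a fast acyl transfer at 0 °C traps the hydroxyl before it can attack the lactone, and the sensitive methacrylate is introduced in the last step.

## Compound list

1 | cis,cis-cyclohexane-1,3,5-triol | O[C@H]1C[C@@H](O)C[C@@H](O)C1 | starting material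
2 | meso cis,cis-5-(tert-butyldimethylsilyloxy)cyclohexane-1,3-diol | O[C@H]1C[C@@H](O)C[C@@H](O[Si](C)(C)C(C)(C)C)C1 | intermediate
3 | (1R,3S,5S)-3-(tert-butyldimethylsilyloxy)-5-hydroxycyclohexyl acetate | O[C@H]1C[C@@H](OC(C)=O)C[C@@H](O[Si](C)(C)C(C)(C)C)C1 | intermediate
4 | cis-(3S,5R)-3-acetoxy-5-(tert-butyldimethylsilyloxy)cyclohexanone (not isolated) | O=C1C[C@@H](OC(C)=O)C[C@@H](O[Si](C)(C)C(C)(C)C)C1 | intermediate
5 | (R)-5-(tert-butyldimethylsilyloxy)cyclohex-2-en-1-one | O=C1C=CC[C@@H](O[Si](C)(C)C(C)(C)C)C1 | intermediate
6 | (5R)-5-(tert-butyldimethylsilyloxy)-1-methylcyclohex-2-en-1-ol, both C1 epimers | CC1(O)C=CC[C@@H](O[Si](C)(C)C(C)(C)C)C1 | intermediate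
7 | (S)-5-(tert-butyldimethylsilyloxy)-3-methylcyclohex-2-en-1-one | O=C1C=C(C)C[C@H](O[Si](C)(C)C(C)(C)C)C1 | intermediate
8 | cyclobutanone | O=C1CCC1 | starting material
9 | cyclobutanone N,N-dimethylhydrazone | CN(C)N=C1CCC1 | intermediate
10 | 2-methylcyclobutanone N,N-dimethylhydrazone (not isolated) | CC1CCC1=NN(C)C | intermediate
11 | 2-methylcyclobutanone, racemic | CC1CCC1=O | intermediate
12 | 1-(triethylsilyloxy)-2-methylcyclobut-1-ene | CC1=C(O[Si](CC)(CC)CC)CC1 | intermediate
13 | cis-anti-cis tricyclo[4.4.0.0(2,5)]decanone photoadduct, cyclobutane anti to O8, (8S) | CC[Si](CC)(CC)O[C@]12CC[C@@]1(C)[C@@H]1C(=O)C[C@@H](O[Si](C)(C)C(C)(C)C)C[C@@]12C | intermediate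
14 | 2,2-dimethyl-1,3-dioxan-5-one | CC1(C)OCC(=O)CO1 | starting material
15 | lithium aldolate of 13 and 14, C7 configuration immaterial (not isolated) | CC[Si](CC)(CC)O[C@]12CC[C@@]1(C)[C@@H]1C(=O)C(C3([O-])COC(C)(C)OC3)[C@@H](O[Si](C)(C)C(C)(C)C)C[C@@]12C.[Li+] | intermediate
16 | aldol trifluoroacetate (not isolated) | CC[Si](CC)(CC)O[C@]12CC[C@@]1(C)[C@@H]1C(=O)C(C3(OC(=O)C(F)(F)F)COC(C)(C)OC3)[C@@H](O[Si](C)(C)C(C)(C)C)C[C@@]12C | intermediate
17 | key-step precursor: cis-anti-cis tricyclic ketone with C7 dioxanylidene | CC[Si](CC)(CC)O[C@]12CC[C@@]1(C)[C@@H]1C(=O)C(=C3COC(C)(C)OC3)[C@@H](O[Si](C)(C)C(C)(C)C)C[C@@]12C | intermediate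
18 | key-step product: 1-silyloxycyclodeca-1(10),4-dien-6-one with C7 dioxanylidene, C1=C10 ring-trans, C4=C5 ring-cis, (8S) | CC(C)(C)[Si](C)(C)O[C@H]1C/C(C)=C(O[Si](CC)(CC)CC)/CC/C(C)=C\C(=O)C1=C2COC(C)(C)OC2 | intermediate
19 | (6R,8S)-bis-allylic alcohol | CC(C)(C)[Si](C)(C)O[C@H]1C/C(C)=C(O[Si](CC)(CC)CC)/CC/C(C)=C\[C@@H](O)C1=C2COC(C)(C)OC2 | intermediate
20 | 1,10-silyloxy epoxide, oxygen on the outer face (not isolated) | CC(C)(C)[Si](C)(C)O[C@H]1C[C@]2(C)O[C@@]2(O[Si](CC)(CC)CC)CC/C(C)=C\[C@@H](O)C1=C3COC(C)(C)OC3 | intermediate
21 | (6R,8S,10S)-10-triethylsilyloxy 1-ketone acetonide (not isolated) | CC(C)(C)[Si](C)(C)O[C@H]1C[C@](C)(O[Si](CC)(CC)CC)C(=O)CC/C(C)=C\[C@@H](O)C1=C2COC(C)(C)OC2 | intermediate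
22 | (6R,8S,10S)-6,10,12,13-tetrol 1-ketone, C8 silyl ether | CC(C)(C)[Si](C)(C)O[C@H]1C[C@](C)(O)C(=O)CC/C(C)=C\[C@@H](O)C1=C(CO)CO | intermediate
23 | 12,6-lactol, C12 configuration immaterial (not isolated) | CC(C)(C)[Si](C)(C)O[C@H]1C[C@](C)(O)C(=O)CC/C(C)=C\[C@H]2OC(O)C(CO)=C12 | intermediate
24 | 10,13-dihydroxy 12,6-olide | CC(C)(C)[Si](C)(C)O[C@H]1C[C@](C)(O)C(=O)CC/C(C)=C\[C@H]2OC(=O)C(CO)=C12 | intermediate
25 | 10-hydroxy-13-oxo 12,6-olide (formyl butenolide) | CC(C)(C)[Si](C)(C)O[C@H]1C[C@](C)(O)C(=O)CC/C(C)=C\[C@H]2OC(=O)C(C=O)=C12 | intermediate
26 | 10,13-diacetate, C8 silyl ether | CC(C)(C)[Si](C)(C)O[C@H]1C[C@](C)(OC(C)=O)C(=O)CC/C(C)=C\[C@H]2OC(=O)C(COC(C)=O)=C12 | intermediate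
27 | 10,13-diacetate, C8 alcohol | O[C@H]1C[C@](C)(OC(C)=O)C(=O)CC/C(C)=C\[C@H]2OC(=O)C(COC(C)=O)=C12 | intermediate
28 | CNP0115165.3 | C=C(C)C(=O)O[C@H]1C[C@](C)(OC(C)=O)C(=O)CC/C(C)=C\[C@H]2OC(=O)C(COC(C)=O)=C12 | target

## Step count and least certain steps

Total: 18 steps. Longest linear sequence: 15 steps (steps 1–5 and 9–18); steps 6–8 form a three-step branch that joins at step 9.

Step 11 (key step). Most likely to go wrong: partition of the diyl toward C2–C3 scission, or loss of the ring-opened dienone by a Cope shift or by thermal dienolisation of the alkylidene ketone (1,5-hydrogen shift from the dioxane CH2 cis to the carbonyl). The temperature needed for homolysis lies close to the onset of these processes. Fallback: set out from 13 and open the ring before the alkylidene is in place. Thermolysis of 13 under the same conditions should give the simpler dienone (8S)-8-(tert-butyldimethylsilyloxy)-4,10-dimethyl-1-(triethylsilyloxy)cyclodeca-1(10),4-dien-6-one F1, which has no alkylidene γ-hydrogen. Its kinetic C7 lithium enolate is added to 14 to give the tertiary aldol F2, and dehydration of F2 with the Burgess reagent returns to the route at 18.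

Step 9. Most likely to go wrong: poor facial selectivity with respect to the C8 silyloxy group, because a silyl ether on a flexible six-membered enone is only a modest steering group for a triplet-state addition; the syn adduct would carry through to the C10 epimer. Fallback: set out from 7 and let a much bulkier ether steer the addition. Desilylation with HF·pyridine gives (S)-5-hydroxy-3-methylcyclohex-2-en-1-one F3, and 4,4'-dimethoxytrityl chloride converts it into the dimethoxytrityl ether F4. Photocycloaddition of F4 with 12 gives the anti adduct F5, and dichloroacetic acid removes the trityl group (the tertiary triethylsilyl ether should stay) to give the hydroxy ketone F6. Silylation of F6 with TBSCl returns to the route at 13.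

Step 10. Most likely to go wrong: proton transfer from the enolisable ketone 14 to the enolate, reversal of the congested tertiary aldolate before it is trapped, or β-elimination of the C8 silyloxy group from the C7 enolate. Fallback: set out from 13 and form C7=C11 by olefination. The C7 enolate is O-phosphorylated with ClP(O)(OEt)2 to the enol phosphate F7, and LiN(i-Pr)2 then induces the 1,3-phosphoryl shift from oxygen to C7 to give the β-keto phosphonate F8. A Horner–Wadsworth–Emmons reaction of F8 with 14 returns to the route at 17.

Step 12. Most likely to go wrong: poor facial selectivity, because both flanks of C6 are alkenyl and the catalyst must tell a fully substituted sp2 carbon from a CH carbon while the planar-chiral ring imposes its own peripheral bias. Fallback: set out from 18 with a substrate-controlled Luche reduction (NaBH4, CeCl3·7H2O) and separate 19 from its C6 epimer F9. F9 is returned to 18 by MnO2 oxidation for another pass, and the route is rejoined at 19.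

Step 13. Most likely to go wrong: competing epoxidation of C4=C5 and C7=C11, which become electron-rich allylic-alcohol alkenes once C6 is reduced, and acid-promoted ionisation of the bis-allylic C6 carbinol during the unveiling. Fallback: set out from 18 and change the order. Rubottom oxidation of the dienone 18, in which the C6 carbonyl deactivates both other alkenes, goes through the silyloxy epoxide F10 to the α-silyloxy dione F11. The C6 ketone of F11 is then reduced as in step 12, the C1 ketone being shielded by the adjacent quaternary silyloxy carbon; this rejoins the route at 21, which aqueous acetic acid unveils to 22.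

Step 14. Most likely to go wrong: oxidation of the bis-allylic C6 carbinol before the lactol has closed, or loss of the strongly electrophilic formyl butenolide by hydration or conjugate addition during the long exposure needed to oxidise both arms. Fallback: set out from 22 and converge at the acid level. Oxidation of both primary alcohols with TEMPO/NaOCl/NaClO2 gives the alkylidene malonic acid F12. Its carboxyl group cis to the C6 hydroxyl should lactonise spontaneously to the carboxy butenolide F13, and chemoselective reduction of the free acid with BH3·SMe2 returns to the route at 24.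

## Further compounds

F1 | step 11 | (8S)-8-(tert-butyldimethylsilyloxy)-4,10-dimethyl-1-(triethylsilyloxy)cyclodeca-1(10),4-dien-6-one | CC(C)(C)[Si](C)(C)O[C@H]1C/C(C)=C(O[Si](CC)(CC)CC)/CC/C(C)=C\C(=O)C1
F2 | step 11 | tertiary aldol of F1 with 14 (C7 configuration immaterial) | CC(C)(C)[Si](C)(C)O[C@H]1C/C(C)=C(O[Si](CC)(CC)CC)/CC/C(C)=C\C(=O)C1C1(O)COC(C)(C)OC1
F3 | step 9 | (S)-5-hydroxy-3-methylcyclohex-2-en-1-one | CC1=CC(=O)C[C@@H](O)C1
F4 | step 9 | (S)-5-(4,4'-dimethoxytrityloxy)-3-methylcyclohex-2-en-1-one | CC1=CC(=O)C[C@@H](OC(c2ccccc2)(c2ccc(OC)cc2)c2ccc(OC)cc2)C1
F5 | step 9 | cis-anti-cis photoadduct with C8 dimethoxytrityl ether | CC[Si](CC)(CC)O[C@]12CC[C@@]1(C)[C@@H]1C(=O)C[C@@H](OC(c3ccccc3)(c3ccc(OC)cc3)c3ccc(OC)cc3)C[C@@]12C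
F6 | step 9 | cis-anti-cis photoadduct with free C8 hydroxyl | CC[Si](CC)(CC)O[C@]12CC[C@@]1(C)[C@@H]1C(=O)C[C@@H](O)C[C@@]12C
F7 | step 10 | C6 diethyl enol phosphate of 13 | CC[Si](CC)(CC)O[C@]12CC[C@@]1(C)[C@@H]1C(OP(=O)(OCC)OCC)=C[C@@H](O[Si](C)(C)C(C)(C)C)C[C@@]12C
F8 | step 10 | C7 diethyl phosphonate of 13 (β-keto phosphonate) | CC[Si](CC)(CC)O[C@]12CC[C@@]1(C)[C@@H]1C(=O)C(P(=O)(OCC)OCC)[C@@H](O[Si](C)(C)C(C)(C)C)C[C@@]12C
F9 | step 12 | (6S,8S)-bis-allylic alcohol, C6 epimer of 19 | CC(C)(C)[Si](C)(C)O[C@H]1C/C(C)=C(O[Si](CC)(CC)CC)/CC/C(C)=C\[C@H](O)C1=C2COC(C)(C)OC2
F10 | step 13 | 1,10-silyloxy epoxide of 18 | CC(C)(C)[Si](C)(C)O[C@H]1C[C@]2(C)O[C@@]2(O[Si](CC)(CC)CC)CC/C(C)=C\C(=O)C1=C3COC(C)(C)OC3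
F11 | step 13 | (8S,10S)-10-triethylsilyloxy 1,6-dione acetonide | CC(C)(C)[Si](C)(C)O[C@H]1C[C@](C)(O[Si](CC)(CC)CC)C(=O)CC/C(C)=C\C(=O)C1=C2COC(C)(C)OC2
F12 | step 14 | alkylidene malonic acid from 22 | CC(C)(C)[Si](C)(C)O[C@H]1C[C@](C)(O)C(=O)CC/C(C)=C\[C@@H](O)C1=C(C(=O)O)C(=O)O
F13 | step 14 | 13-carboxy 12,6-olide | CC(C)(C)[Si](C)(C)O[C@H]1C[C@](C)(O)C(=O)CC/C(C)=C\[C@H]2OC(=O)C(C(=O)O)=C12
A1 | alternative 1 | open-chain (Z)-enal with tethered propargylic acetate, C1 dioxolane | O=C/C=C(C)\CCC1(OCCO1)[C@@](C)(OC(C)=O)C[C@H](O[Si](C)(C)C(C)(C)C)C#CCOC(C)=O
A2 | alternative 1 | target core as C1 dioxolane and C8 silyl ether | CC(C)(C)[Si](C)(C)O[C@H]1C[C@](C)(OC(C)=O)C2(OCCO2)CC/C(C)=C\[C@H]2OC(=O)C(COC(C)=O)=C12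
A3 | alternative 2 | cis-fused decalin-1,6-diol (one cis-diol diastereomer drawn) | CC1=C[C@@]2(O)[C@H](OCc3ccc(OC)cc3)[C@@H](O[Si](C)(C)C(C)(C)C)C[C@](C)(OC(C)=O)[C@@]2(O)CC1
A4 | alternative 2 | (Z)-cyclodec-4-ene-1,6-dione with C10 acetate, C8 silyl ether, C7 PMB ether | CC(C)(C)[Si](C)(C)O[C@H]1C[C@](C)(OC(C)=O)C(=O)CC/C(C)=C\C(=O)[C@@H]1OCc1ccc(OC)cc1
A5 | alternative 3 | furan-fused 2-methylene-8-isopropenyl oxocane (one C5 epimer drawn) | C=C1O[C@@H](C(C)=C)c2occ(CO[Si](C)(C)C(C)(C)C)c2[C@@H](O[Si](C)(C)C(C)(C)C)C[C@]1(C)O[Si](CC)(CC)CC
A6 | alternative 3 | furan-fused (Z)-cyclodec-4-en-1-one | CC(C)(C)[Si](C)(C)O[C@H]1C[C@](C)(O[Si](CC)(CC)CC)C(=O)CC/C(C)=C\c2occ(CO[Si](C)(C)C(C)(C)C)c12
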